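All constants are assumed; the flask was simulated.

5 questions stand on this card, and I answer them with one number made from two rate constants.

| flask | first end groups | second end groups | time | remark |
|---|---|---|---|---|
| blue | 20 mM (in portions, 4, over 80 min) | 20.4 mM | 2.0 h | first portion at the start, last at 80 min |
| violet | 20 mM | 20.4 mM (fed, over 80 min) | 2.0 h | all else is in the flask from the start; the feed brings no volume worth counting |
| teal | 20 mM | 20.4 mM | 2.0 h | everything together at the start |
| amber | 20 mM (fed, over 80 min) | 20.4 mM | 2.0 h | all else is in the flask from the start; the feed brings no volume worth counting |

    first end groups + second end groups → links (k1 = 0.036 M⁻¹ s⁻¹)
    first end groups + second end groups → rings, rate k2*[first end groups] as long as [second end groups] is above zero (k2 = 1.9 × 10⁻⁵ s⁻¹)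
    second end groups → decomposed reagent (k3 = 1.9 × 10⁻⁴ s⁻¹)

- the flask with the highest amount of links, in percent of the first end groups charged ("all alike" if they lie within 1.5 percentage points) (blue / violet / teal / amber / all alike)
- final links, as a percentage of the first end groups charged, in blue
- final links, as a percentage of the first end groups charged, in violet
- final links, as a percentage of the first end groups charged, in teal
- final links, as a percentage of the first end groups charged, in amber

A second end group stands at a fork: per unit time it links with a chance that grows with c(first end groups), or it decomposes with a fixed chance. Dividing the decomposition constant by the linking constant gives K = 5.28 mM. I call this the break-even level, the c(first end groups) at which the two chances are equal; their ratio, c/K, is a selectivity factor.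

I follow teal. In the first instants c(first end groups) is 3.79 times K, so linking leads, with a time constant of 23.1 min against 87.7 min for decomposition. Rings start slowly: at the start linking runs 38.7 times as fast. Their rate doesn't fall with c(second end groups), though, so they matter later.

In the middle c(first end groups) sinks toward K, and the linking time constant stretches. With rings left aside, each first end group linked at level c costs one plus K/c second end groups. Summed until second end groups, the limiting reagent here, reach zero, this gives 20.4 mM = 20 mM − a + K·ln(20 mM/a), where a is the end level of first end groups. Putting K in for a on the right returns 6.63 mM. The mean of the two, 5.95 mM, makes the sum 20.5 mM, which is close enough.

So by this balance, an estimate with rings left out, about 70.2 % of the first end groups react. Rings at the end level take about 4.07 %, so I commit to 66.2 % links in teal. For the others I rank without figures: blue's first portion of 5.00 mM lies below K, and amber starts from nothing, so I put both under teal.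

The forecast gives 46 % for blue, 58 % for violet, 65 % for teal and 45 % for amber, and picks teal, holding that “the best flask is the one where both partners are concentrated from the start”. Its teal stands a little below mine.

The flasks give 46.1 % in blue, 58.6 % in violet, 65.5 % in teal and 45.0 % in amber, so teal leads, as the forecast said.

In teal, linking uses second end groups 2.5 times as fast as decomposition after 0.201 h and 1.1 times as fast after 2.00 h, and c(first end groups) over K at that time is 1.09. Teal closes with 29 % of its first end groups unused beside 1.5 % of its second end groups, and after 20.0 h links stand at 65.7 %.

For the neighbour of teal charged with 50 mM of first end groups, the same balance, again with rings left out, puts a at 31.9 mM, so I estimate that 36.2 % of that charge reacts. It computes to 33.0 % links and 3.51 % rings, with 63.5 % of the first end groups left.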